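The route rests on disconnecting the C3=C4 bond of ring A. The cis-3α,4α-diol diester of the target is traced back to a trisubstituted alkene, and that alkene to a ring B cyclohexanone carrying a butenyl chain on quaternary C10 and an isopropenyl group on C5, both relayed in trans fashion from the single stereocentre of (R)-carvone. Ring-closing metathesis then builds ring A, the trans-decalin and the C3=C4 alkene in one operation. The feature exploited is the vicinal trans C5/C10 substitution of ring B, which lets only the C5 isopropenyl group reach the C10 chain. A C9-to-C8 carbonyl shift, dihydroxylation, two acylations and a singlet-oxygen ene reaction complete the route.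

Key step: step 3

Assumption: the C7 configuration carried from 8 to 13 and the C8 configuration of transient 10 are inconsequential, because both carbons become trigonal before the target is reached; isopropenylmagnesium bromide (THF solution) and 4-iodobut-1-ene are taken as purchased.

Step 1
Reactants: 1 (R)-carvone; 2 isopropenylmagnesium bromide
Product: 4 trimethyl{[(3S,5R)-2-methyl-3,5-di(prop-1-en-2-yl)cyclohex-1-en-1-yl]oxy}silane, via bromomagnesium enolate 3 (not isolated)
Conditions: 2, CuBr·SMe2 (10 mol %), THF, −78 → −30 °C; then TMSCl, Et3N, DMPU, −78 °C → rt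
Reagents that add atoms: chlorotrimethylsilane, C[Si](C)(C)Cl
Why: Copper-catalysed conjugate addition of the Grignard reagent should deliver the isopropenyl group axially to the enone β-carbon on the face anti to the existing isopropenyl group (3,5-trans, new centre S), and O-silylation stores the regiodefined enolate as its silyl enol ether.

Step 2
Reactants: 4 trimethyl{[(3S,5R)-2-methyl-3,5-di(prop-1-en-2-yl)cyclohex-1-en-1-yl]oxy}silane; 5 4-iodobut-1-ene
Product: 7 (2S,3S,5R)-2-(but-3-en-1-yl)-2-methyl-3,5-di(prop-1-en-2-yl)cyclohexan-1-one, via lithium enolate 6 (not isolated)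
Conditions: MeLi, THF, 0 °C → rt; then DMPU, 5, −78 °C → rt
Reagents that add atoms: none
Why: Methyllithium cleavage of the silyl enol ether regenerates the tetrasubstituted lithium enolate regiospecifically, and its SN2 C-alkylation (enolate alkylation) by the primary iodide in a dipolar cosolvent should occur anti to the vicinal isopropenyl group, setting the quaternary carbon (future C10, 2S) with the butenyl chain trans to the future C5 substituent.

Step 3
Reactants: 7 (2S,3S,5R)-2-(but-3-en-1-yl)-2-methyl-3,5-di(prop-1-en-2-yl)cyclohexan-1-one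
Product: 8 (5α,7βH,10β)-eudesma-3,11-dien-9-one
Conditions: second-generation Grubbs catalyst (H2IMes)(PCy3)Cl2Ru=CHPh (5 mol %), CH2Cl2 (0.01 M), 40 °C
Reagents that add atoms: none
Why: The ruthenium benzylidene should exchange first onto the monosubstituted butenyl alkene, and the resulting alkylidene then adds across the 1,1-disubstituted isopropenyl group on C5 through a ruthenacyclobutane whose cycloreversion releases ethene and leaves the C3=C4 double bond. The closest known reaction type is ring-closing metathesis of a terminal alkene onto a 2-propenyl group to give a methyl-substituted cyclohexene. Ring A closes as a six-membered carbocycle (C10–C1–C2–C3=C4–C5) fused to ring B across C5–C10. No stereocentre is created; the trans ring fusion (10β-methyl, 5α-H) is already fixed because the two tethers are trans and can both sit equatorial on ring B. The step needs only chemoselection among three alkenes, and ring size secures it, since engaging the C7 isopropenyl group would require a bridged eight-membered ring and intermolecular metathesis of 1,1-disubstituted alkenes is slow at high dilution.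

Step 4
Reactants: 8 (5α,7βH,10β)-eudesma-3,11-dien-9-one
Product: 9 (E)-tosylhydrazone of 8
Conditions: TsNHNH2, PPTS (cat.), EtOH, 70 °C
Reagents that add atoms: p-toluenesulfonyl hydrazide, Cc1ccc(cc1)S(=O)(=O)NN
Why: Acid-catalysed hydrazone formation at the only carbonyl group should give the E isomer, with the sulfonamide nitrogen turned away from quaternary C10 and toward the C8 methylene as the next step requires.

Step 5
Reactants: 9 (E)-tosylhydrazone of 8
Product: 12 (5α,7βH,10β)-8-(methylsulfanyl)eudesma-3,8,11-triene, via lithiated 8-methylsulfanyl hydrazone 10 (not isolated), via 9-lithio vinyl sulfide 11 (not isolated)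
Conditions: n-BuLi (2.2 equiv), THF, −50 °C; MeSSMe, −78 → −30 °C; then n-BuLi (2.5 equiv), −30 °C → rt; H2O
Reagents that add atoms: dimethyl disulfide, CSSC
Why: The hydrazone dianion can form only at C8 and should be sulfenylated there, after which further base triggers the Shapiro reaction (loss of sulfinate and dinitrogen) to a C9 vinyllithium that is protonated on work-up, leaving sulfur on C8 of a C8=C9 alkene while the other alkenes are inert to the base.

Step 6
Reactants: 12 (5α,7βH,10β)-8-(methylsulfanyl)eudesma-3,8,11-triene
Product: 14 (5α,10β)-eudesma-3,7(11)-dien-8-one, via β,γ-unsaturated ketone 13 (not isolated)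
Conditions: HgCl2, MeCN/H2O (3:1), 60 °C; then DBU, CH2Cl2, rt
Reagents that add atoms: water, O
Why: Thiophile-assisted vinyl sulfide hydrolysis (protonation at C9, water capture of the C8 thionium ion) should unmask the C8 ketone and so complete the 1,2-carbonyl transposition, and base-mediated enolisation then moves the 11,12-alkene into conjugation as the tetrasubstituted C7=C11 enone (isopulegone-to-pulegone type isomerisation), erasing the C7 stereocentre.

Step 7
Reactants: 14 (5α,10β)-eudesma-3,7(11)-dien-8-one
Product: 15 (3α,4α,5α,10β)-3,4-dihydroxyeudesm-7(11)-en-8-one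
Conditions: OsO4 (2 mol %), NMO, acetone/H2O (5:1), 0 °C → rt
Reagents that add atoms: N-methylmorpholine N-oxide, C[N+]1([O-])CCOCC1; water, O
Why: Upjohn dihydroxylation should select the electron-rich trisubstituted C3=C4 alkene over the electron-poor tetrasubstituted enone alkene, and the [3+2] osmylation should occur on the α-face, opposite the axial 10β-methyl group, setting C3 and C4 together as the cis-3α,4α-diol.

Step 8
Reactants: 15 (3α,4α,5α,10β)-3,4-dihydroxyeudesm-7(11)-en-8-one; 16 angelic acid
Product: 18 (3α,4α,5α,10β)-4-hydroxy-8-oxoeudesm-7(11)-en-3-yl (Z)-2-methylbut-2-enoate, via angelic 2,4,6-trichlorobenzoic anhydride 17 (not isolated)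
Conditions: 16, 2,4,6-Cl3C6H2COCl, Et3N, toluene, rt; then 15, 80 °C
Reagents that add atoms: none
Why: Yamaguchi-type esterification through the mixed anhydride, run without a nucleophilic catalyst, should acylate only the secondary 3α-hydroxyl (the tertiary 4α-hydroxyl is too hindered) and keep the Z geometry of the 2-methylbut-2-enoyl group.

Step 9
Reactants: 18 (3α,4α,5α,10β)-4-hydroxy-8-oxoeudesm-7(11)-en-3-yl (Z)-2-methylbut-2-enoate
Product: 19 (3α,4α,5α,10β)-4-acetoxy-8-oxoeudesm-7(11)-en-3-yl (Z)-2-methylbut-2-enoate
Conditions: Ac2O, Sc(OTf)3 (5 mol %), MeCN, −20 °C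
Reagents that add atoms: acetic anhydride, CC(=O)OC(C)=O
Why: Lewis-acid-catalysed acylation with the anhydride is an established way to acetylate hindered tertiary alcohols at low temperature and, being non-basic, should avoid alkoxide-mediated 1,2-migration of the neighbouring angelate and its Z-to-E isomerisation.

Step 10
Reactants: 19 (3α,4α,5α,10β)-4-acetoxy-8-oxoeudesm-7(11)-en-3-yl (Z)-2-methylbut-2-enoate
Product: 20 (3α,4α,5α,10β)-4-acetoxy-11-hydroperoxy-8-oxoeudesm-6-en-3-yl (Z)-2-methylbut-2-enoate (CNP0225062.1)
Conditions: O2, tetraphenylporphyrin (cat.), CH2Cl2, visible light (>500 nm), −10 °C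
Reagents that add atoms: oxygen, O=O
Why: The Schenck ene reaction of singlet oxygen with the s-cis-locked enone should follow the geminal rule for α,β-unsaturated carbonyl compounds, bonding oxygen to the β-carbon C11 and removing the axial 6β-hydrogen so that the alkene shifts to C6=C7 in conjugation with C8=O, while C11 carries two methyl groups (no new stereocentre) and the electron-poor angelate alkene should react far more slowly under long-wavelength light.

Compound list
1 | (R)-carvone | CC1=CC[C@@H](C(C)=C)CC1=O | starting material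
2 | isopropenylmagnesium bromide | CC(=C)[Mg]Br | starting material
3 | bromomagnesium (3S,5R)-2-methyl-3,5-di(prop-1-en-2-yl)cyclohex-1-en-1-olate | CC1=C(O[Mg]Br)C[C@H](C(C)=C)C[C@H]1C(C)=C | intermediate
4 | trimethyl{[(3S,5R)-2-methyl-3,5-di(prop-1-en-2-yl)cyclohex-1-en-1-yl]oxy}silane (two isopropenyl groups trans) | CC1=C(O[Si](C)(C)C)C[C@H](C(C)=C)C[C@H]1C(C)=C | intermediate
5 | 4-iodobut-1-ene | C=CCCI | starting material
6 | lithium (3S,5R)-2-methyl-3,5-di(prop-1-en-2-yl)cyclohex-1-en-1-olate | CC1=C(O[Li])C[C@H](C(C)=C)C[C@H]1C(C)=C | intermediate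
7 | (2S,3S,5R)-2-(but-3-en-1-yl)-2-methyl-3,5-di(prop-1-en-2-yl)cyclohexan-1-one (butenyl trans to the 3-isopropenyl group; 3- and 5-isopropenyl groups trans) | C=CCC[C@]1(C)C(=O)C[C@H](C(C)=C)C[C@H]1C(C)=C | intermediate
8 | (5α,7βH,10β)-eudesma-3,11-dien-9-one (trans-decalin; 10β-methyl; 5α-H; isopropenyl α on C7) | CC1=CCC[C@]2(C)C(=O)C[C@H](C(C)=C)C[C@@H]12 | intermediate
9 | (E)-tosylhydrazone of 8 (sulfonamide nitrogen anti to C10) | CC1=CCC[C@]2(C)/C(=N/NS(=O)(=O)c3ccc(C)cc3)C[C@H](C(C)=C)C[C@@H]12 | intermediate
10 | N-lithio tosylhydrazone of (5α,7βH,10β)-8β-(methylsulfanyl)eudesma-3,11-dien-9-one | CC1=CCC[C@]2(C)/C(=N/N([Li])S(=O)(=O)c3ccc(C)cc3)[C@@H](SC)[C@H](C(C)=C)C[C@@H]12 | intermediate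
11 | (5α,7βH,10β)-9-lithio-8-(methylsulfanyl)eudesma-3,8,11-triene | CC1=CCC[C@]2(C)C([Li])=C(SC)[C@H](C(C)=C)C[C@@H]12 | intermediate
12 | (5α,7βH,10β)-8-(methylsulfanyl)eudesma-3,8,11-triene | CC1=CCC[C@]2(C)C=C(SC)[C@H](C(C)=C)C[C@@H]12 | intermediate
13 | (5α,7βH,10β)-eudesma-3,11-dien-8-one | CC1=CCC[C@]2(C)CC(=O)[C@H](C(C)=C)C[C@@H]12 | intermediate
14 | (5α,10β)-eudesma-3,7(11)-dien-8-one | CC1=CCC[C@]2(C)CC(=O)C(=C(C)C)C[C@@H]12 | intermediate
15 | (3α,4α,5α,10β)-3,4-dihydroxyeudesm-7(11)-en-8-one (both hydroxyls α; C15 methyl β) | O[C@@H]1CC[C@]2(C)CC(=O)C(=C(C)C)C[C@H]2[C@]1(C)O | intermediate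
16 | angelic acid, (Z)-2-methylbut-2-enoic acid | C/C=C(/C)C(=O)O | starting material
17 | (Z)-2-methylbut-2-enoic 2,4,6-trichlorobenzoic anhydride | C/C=C(/C)C(=O)OC(=O)c1c(Cl)cc(Cl)cc1Cl | intermediate
18 | (3α,4α,5α,10β)-4-hydroxy-8-oxoeudesm-7(11)-en-3-yl (Z)-2-methylbut-2-enoate | C/C=C(/C)C(=O)O[C@@H]1CC[C@]2(C)CC(=O)C(=C(C)C)C[C@H]2[C@]1(C)O | intermediate
19 | (3α,4α,5α,10β)-4-acetoxy-8-oxoeudesm-7(11)-en-3-yl (Z)-2-methylbut-2-enoate | C/C=C(/C)C(=O)O[C@@H]1CC[C@]2(C)CC(=O)C(=C(C)C)C[C@H]2[C@]1(C)OC(C)=O | intermediate
20 | (3α,4α,5α,10β)-4-acetoxy-11-hydroperoxy-8-oxoeudesm-6-en-3-yl (Z)-2-methylbut-2-enoate, CNP0225062.1 | C/C=C(/C)C(=O)O[C@@H]1CC[C@]2(C)CC(=O)C(C(C)(C)OO)=C[C@H]2[C@]1(C)OC(C)=O | target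

Total step count: 10
Longest linear sequence: 10 steps, from (R)-carvone 1 to target 20

Steps most likely to fail

Step 5 (sulfenylation and Shapiro elimination). The dianion may form incompletely at the hindered C8 position. Proton exchange between sulfenylated and unsulfenylated anions may cause double sulfenylation. Dinitrogen may also be lost before sulfur is attached, which would leave a plain C8=C9 alkene with no handle for oxygen. The fallback sets out from ketone 8 and moves the carbonyl by palladium/norbornene catalysis instead. KN(SiMe3)2 and PhNTf2 in THF at −78 °C should give the C8=C9 enol triflate F1. A Catellani-type reaction should then aminate C8 and replace the triflate on C9 by hydrogen, giving the morpholine enamine F2. Its conditions would be Pd(OAc)2, a triarylphosphine, an amide-substituted norbornene as cocatalyst, N-(benzoyloxy)morpholine, i-PrOH as hydride donor, Cs2CO3, 1,4-dioxane, 100 °C. Aqueous HCl hydrolysis followed by DBU, as in step 6, returns to the route at enone 14.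

Step 9 (acetylation of the tertiary hydroxyl). Acylation of the hindered 4α-hydroxyl may stall. The Lewis acid may ionise C4 and cause elimination. The angeloyl group may also transfer from O3 to O4, so that the two esters end up exchanged. The fallback sets out from diol 15 and reverses the order of the acylations with a temporary silyl group. TESCl and imidazole in DMF should silylate the secondary hydroxyl to give the 3α-triethylsilyl ether F3. The tertiary hydroxyl is then acetylated under forcing nucleophilic catalysis (Ac2O, DMAP, Et3N, 50 °C), with no angelate present to isomerise or migrate, giving the silyl ether acetate F4. HF·pyridine in THF at 0 °C should free the 3α-hydroxyl under acidic conditions that do not favour acetyl migration, giving the hydroxy acetate F5. Angeloylation of F5 with the mixed anhydride 17, as in step 8, returns to the route at diester 19.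

Step 2 (enolate alkylation). The hindered enolate may act as a base toward the homoallylic iodide, losing HI to butadiene, or may be alkylated on oxygen; either way mostly unalkylated ketone would return. The fallback sets out from silyl enol ether 4 and attaches the four-carbon chain by conjugate addition and olefination. Mukaiyama–Michael addition to acrolein (BF3·OEt2, i-PrOH, MeNO2/CH2Cl2, −20 °C) should give the keto aldehyde F6 with the same facial preference, anti to the vicinal isopropenyl group. Wittig methylenation of the aldehyde (Ph3P=CH2, THF, −78 → 0 °C), which the hindered α-quaternary ketone should not undergo at low temperature, returns to the route at 7.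

Further compounds
F1 | step 5 | (5α,7βH,10β)-eudesma-3,8,11-trien-9-yl trifluoromethanesulfonate | CC1=CCC[C@]2(C)C(OS(=O)(=O)C(F)(F)F)=C[C@H](C(C)=C)C[C@@H]12
F2 | step 5 | 4-[(5α,7βH,10β)-eudesma-3,8,11-trien-8-yl]morpholine | CC1=CCC[C@]2(C)C=C(N3CCOCC3)[C@H](C(C)=C)C[C@@H]12
F3 | step 9 | (3α,4α,5α,10β)-4-hydroxy-3-(triethylsilyloxy)eudesm-7(11)-en-8-one | CC[Si](CC)(CC)O[C@@H]1CC[C@]2(C)CC(=O)C(=C(C)C)C[C@H]2[C@]1(C)O
F4 | step 9 | (3α,4α,5α,10β)-8-oxo-3-(triethylsilyloxy)eudesm-7(11)-en-4-yl acetate | CC[Si](CC)(CC)O[C@@H]1CC[C@]2(C)CC(=O)C(=C(C)C)C[C@H]2[C@]1(C)OC(C)=O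
F5 | step 9 | (3α,4α,5α,10β)-3-hydroxy-8-oxoeudesm-7(11)-en-4-yl acetate | O[C@@H]1CC[C@]2(C)CC(=O)C(=C(C)C)C[C@H]2[C@]1(C)OC(C)=O
F6 | step 2 | 3-[(1S,2S,4R)-1-methyl-6-oxo-2,4-di(prop-1-en-2-yl)cyclohexyl]propanal | O=CCC[C@]1(C)C(=O)C[C@H](C(C)=C)C[C@H]1C(C)=C
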